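**Assumption:** the target is taken exactly as drawn, which corresponds to (2S) at the dihydrofuran carbon and (S) in the 2-methylbutanoyl chain; the pyranone is handled as its 4-hydroxy-2-pyranone tautomer.

Numbering used below: ring A is the benzene ring (C3a, C4, C5, C6, C7, C7a), ring B the dihydrofuran (O1, C2, C3, C3a, C7a), ring C the pyranone (O1', C2'–C6'); the acyl chain is C1''–C4''.

## The problem

- The target is a hexasubstituted benzene of the acylphloroglucinol type. Ring A carries oxygen at C4, C6 and C7a, the 2-methylbutanoyl group at C7, the methylene bridge to ring C at C5, and C3 of ring B at C3a.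
- The central difficulty is regiochemical. Of the three phloroglucinol oxygens only the one at C7a, between the acyl-bearing C7 and C3a, may become O1 of ring B. The oxygen at C4 flanks C3a equally well and is the more acidic and more nucleophilic of the two.
- Ring B holds the stereocentre C2 (S), which is allylic, bonded to an aryl ether oxygen, and bears an isopropenyl group. It is remote from the second stereocentre C2'' (S), so neither can control the other and each must be set independently.
- C2'' is alpha to an aryl ketone and can be lost by enolisation under strong acid or base. The isopropenyl group and the allylic C2–O1 bond will not survive strong protic or Lewis acids (addition, ionisation, isomerisation to the benzofuran).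
- The methylene bridge joins two carbons that are both nucleophilic (C5 of ring A and C3' of ring C), so a one-carbon electrophile must be placed between them without forming homodimers.
- The feature that makes the key step possible is twofold. The C7 carbonyl chelates the hydroxyl on the neighbouring C7a and thereby marks that one oxygen: it stays free when the others are capped, and it directs iodination to the adjacent C3a. And the unit O1–C2(isopropenyl)–C3 is, atom for atom, isoprene added across the C7a oxygen and C3a.

## Retrosynthesis

**Methylene bridge (C5–CH2 and CH2–C3').** Target 16 is cut at both bonds of the bridge into dihydrobenzofurandiol 9, pyranone 13 and a one-carbon iminium electrophile.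
- This is the most convergent cut: it divides the molecule into a C16 and a C8 half.
- C5 is the only unsubstituted position of ring A in 9, so no regiochemical question arises.
- Done last, it keeps the acidic, chelating pyranone enol away from the ring B closure.
- The forward reaction must charge the pyranone with the methylene first (Mannich base 14, then methylidene dione 15) to suppress homodimers, and must run under neutral conditions.

**Protecting groups (two O–CH2OMe bonds).** Diol 9 comes from bis-MOM ether 8. The acetals exist only to silence the C4 oxygen during ring B closure (the C6 acetal comes along for free). Their removal must avoid protic acid.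

**Ring B (C3a–C3 and O1–C2), the key cut.** 8 is cut into iodophenol 6 and isoprene 7.
- Cutting O1–C2 alone (allylic etherification or epoxide opening) would require a five-carbon chain to be assembled on the arene beforehand, with its own geometry and oxidation-level problems.
- Cutting both bonds removes ring B, the stereocentre C2 and five carbons in one operation and leaves a flat arene whose only stereocentre comes from the chiral pool.
- C3a is natively nucleophilic, as is the diene terminus. The iodine reverses the polarity of C3a, so palladium can join two carbons of like polarity.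
- The forward reaction must insert isoprene at its unsubstituted double bond, close the ring through oxygen rather than undergo beta-hydride elimination, and set C2 under ligand control, without disturbing C2''.

**C–I bond and acetals.** 6 comes from 5 by iodination and 5 from triol 4 by double acetalisation. Both regiochemical decisions are delegated to the ketone.
- 4 has a symmetrical aryl ring, so capping the para hydroxyl and either ortho hydroxyl gives the same compound 5.
- In 5 the remaining chelated phenol directs iodine to its ortho carbon, the future C3a.
- The precursor 4 has no regiochemical information beyond its acyl group.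

**Aryl–acyl bond.** 4 is cut into phloroglucinol 2 and (S)-2-methylbutanoic acid 1 (through chloride 3). The threefold symmetry of 2 makes monoacylation regiochemically trivial, and the chiral pool supplies C2''. The forward reaction must not racemise the acid.

**Ring C (lactone C–O and C4–C5 of the keto ester chain).** Pyranone 13 comes from diketo ester 12, and 12 from methyl 3-oxopentanoate 10 and the propanoyl donor 11. Two commercial C6 and C3 pieces give the ring in one telescoped operation.

## Roads not taken

**Alternative 1:** the biomimetic route, which is the obvious one.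
- Cut: C3a–C3 by Friedel–Crafts prenylation of 4 to the C-prenyl triol A1, then O1–C2 by asymmetric epoxidation and phenol opening to the tertiary alcohol A2, then dehydration to 9.
- Why it is worse: prenylation of free acylphloroglucinols gives mono-, di- and O-alkylated mixtures. The epoxide of A1 can be opened by either flanking hydroxyl; the more nucleophilic para hydroxyl leads to the isomer A3, and 6-endo opening leads to chromanols. The final dehydration must choose between the methyl hydrogens and C2–H and risks aromatisation to the benzofuran.
- Regiocontrol would need the same protecting groups as the chosen route, in a longer sequence.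

**Alternative 2:** intramolecular asymmetric allylic etherification.
- Cut: O1–C2 only. The (E)-allylic carbonate A4 would be ionised by zerovalent palladium with a chiral diphosphine and closed by the phenol.
- Why it is worse: the reaction type is reliable for 2-isopropenyl dihydrobenzofurans, but A4 needs three to four extra steps from 6 (allylation, cross-metathesis with the second-generation Grubbs catalyst, reduction, carbonate formation beside a free phenol) and control of alkene geometry.
- Its key step makes one bond; the chosen step makes two from isoprene itself.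

**Alternative 3:** reversed order, exploiting the symmetry of phloroglucinol.
- Cut: annulate 2-iodobenzene-1,3,5-triol A5 with isoprene 7 to the diol A6, where all oxygens are equivalent and no protection is needed; then acylate at C7 and alkylate at C5.
- Why it is worse: in A6 both C5 and C7 are doubly activated, so the regiochemical problem is only moved. It is moved to a Friedel–Crafts acylation whose Lewis acid would ionise the allylic C2–O1 bond, add to the isopropenyl group and endanger C2''.
- The chosen plan uses the acyl group as the control element instead of making it the thing to be controlled.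

Key step: step 4

## Route

Step 1
Reactants: 1 (2S)-2-methylbutanoic acid; 2 benzene-1,3,5-triol (phloroglucinol)
Product: 4 (2S)-2-methyl-1-(2,4,6-trihydroxyphenyl)butan-1-one, via (2S)-2-methylbutanoyl chloride 3 (not isolated)
Conditions: (COCl)2 (1.0 equiv), cat. DMF, CH2Cl2, 0 °C to rt; then 2, AlCl3 (3.5 equiv), PhNO2/CH2Cl2, 0 °C to rt
Reagents that add atoms: none
Why: Friedel–Crafts C-acylation of phloroglucinol should stop at the monoketone because the product is deactivated and bound to aluminium; the stereocentre comes from the chiral pool acid and should be kept if the chloride is made under neutral conditions and the acylation is run cold.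

Step 2
Reactants: 4 (2S)-2-methyl-1-(2,4,6-trihydroxyphenyl)butan-1-one
Product: 5 (2S)-1-[2-hydroxy-4,6-bis(methoxymethoxy)phenyl]-2-methylbutan-1-one
Conditions: MOMCl (2.2 equiv), i-Pr2NEt (2.5 equiv), CH2Cl2, 0 °C to rt
Reagents that add atoms: chloromethyl methyl ether, COCCl
Why: O-alkylation of the phenols with the chloromethyl ether; once the para hydroxyl and one ortho hydroxyl are capped, the last one is locked in a hydrogen bond to the ketone and should stay free, and the ring symmetry of 4 makes 5 a single compound.

Step 3
Reactants: 5 (2S)-1-[2-hydroxy-4,6-bis(methoxymethoxy)phenyl]-2-methylbutan-1-one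
Product: 6 (2S)-1-[2-hydroxy-3-iodo-4,6-bis(methoxymethoxy)phenyl]-2-methylbutan-1-one
Conditions: BnMe3N·ICl2 (1.0 equiv), NaHCO3, CH2Cl2/MeOH, 0 °C to rt
Reagents that add atoms: benzyltrimethylammonium dichloroiodate, C[N+](C)(C)Cc1ccccc1.Cl[I-]Cl
Why: Electrophilic aromatic iodination, directed by the chelated phenol to its ortho carbon as is known for 2-hydroxy-4,6-dialkoxyaryl ketones; the hydrogencarbonate buffer should keep the acetals intact.

Step 4
Reactants: 6 (2S)-1-[2-hydroxy-3-iodo-4,6-bis(methoxymethoxy)phenyl]-2-methylbutan-1-one; 7 2-methylbuta-1,3-diene (isoprene)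
Product: 8 (2S)-1-[(2S)-4,6-bis(methoxymethoxy)-2-(prop-1-en-2-yl)-2,3-dihydro-1-benzofuran-7-yl]-2-methylbutan-1-one
Conditions: Pd2(dba)3·CHCl3 (5 mol%), chiral sulfinamide monophosphine ligand of the TY-Phos type (12 mol%, enantiomer chosen for 2S), K2CO3 (2 equiv), 7 (5 equiv), 1,4-dioxane, 80 °C, sealed tube
Reagents that add atoms: none
Why: Oxidative addition of the C–I bond of 6 to zerovalent palladium is followed by syn carbopalladation of the unsubstituted vinyl end of isoprene (aryl to the terminal CH2, which becomes C3), and the resulting η3-allylpalladium unit, with the methyl group on its central carbon, is captured at its inner terminus by the neighbouring phenoxide to form O1–C2 and return zerovalent palladium. The closest known reaction is the Larock heteroannulation of o-iodophenols with 1,3-dienes and its enantioselective Heck/Tsuji–Trost form with chiral monophosphine ligands, which turns isoprene into 2-isopropenyl-2,3-dihydrobenzofurans. Ring B is closed by a 5-exo allylic etherification after the intermolecular C3a–C3 bond has been made; attack at the outer CH2 terminus would need a seven-membered ring and should not compete. The new stereocentre C2 is set in this C–O bond formation under control of the chiral ligand (the two faces of the allyl unit can exchange through the η1 form at its CH2 terminus), so the ligand enantiomer is chosen for 2S and the distant acyl stereocentre has no say. Three selectivities are needed: insertion at the less hindered double bond of isoprene, which the doubly ortho-substituted arylpalladium should enforce; closure through the oxygen next to the acyl group, which is secured because it is the only free hydroxyl and the oxygen on the other side of the iodinated carbon is capped as its MOM ether; and C–O bond formation ahead of beta-hydride elimination to an aryl diene, which the intramolecular phenoxide should favour. K2CO3 in dioxane is mild enough that the hindered ketone should not enolise at C2'', and the MOM ethers are inert.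

Step 5
Reactants: 8 (2S)-1-[(2S)-4,6-bis(methoxymethoxy)-2-(prop-1-en-2-yl)-2,3-dihydro-1-benzofuran-7-yl]-2-methylbutan-1-one
Product: 9 (2S)-1-[(2S)-4,6-dihydroxy-2-(prop-1-en-2-yl)-2,3-dihydro-1-benzofuran-7-yl]-2-methylbutan-1-one
Conditions: ZnBr2 (1 equiv per MOM), n-PrSH (2 equiv per MOM), CH2Cl2, 0 °C, short reaction time
Reagents that add atoms: none
Why: Lewis acid-assisted transfer of the methoxymethyl group from the phenol oxygens to the thiol is fast at 0 °C and needs no protic acid, so the isopropenyl group and the allylic C2–O1 bond should survive; neither stereocentre takes part.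

Step 6
Reactants: 10 methyl 3-oxopentanoate; 11 N-methoxy-N-methylpropanamide
Product: 13 6-ethyl-4-hydroxy-5-methyl-2H-pyran-2-one, via methyl 4-methyl-3,5-dioxoheptanoate 12 (not isolated)
Conditions: NaH (1.1 equiv), THF, 0 °C; n-BuLi (1.05 equiv), 0 °C; then 11, 0 °C to rt; aq. HCl quench; crude 12, DBU (0.5 equiv), toluene, reflux
Reagents that add atoms: none
Why: Acylation of the beta-keto ester dianion at its gamma carbon by the Weinreb amide (Huckin–Weiler dianion chemistry) gives the 3,5-diketo ester, whose C5 enol oxygen lactonises onto the ester under DBU with loss of methanol; the methyl-bearing carbon becomes sp2, so no stereocentre arises.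

Step 7
Reactants: 13 6-ethyl-4-hydroxy-5-methyl-2H-pyran-2-one; 9 (2S)-1-[(2S)-4,6-dihydroxy-2-(prop-1-en-2-yl)-2,3-dihydro-1-benzofuran-7-yl]-2-methylbutan-1-one
Product: 16 3-{[(2S)-4,6-dihydroxy-7-[(2S)-2-methylbutanoyl]-2-(prop-1-en-2-yl)-2,3-dihydro-1-benzofuran-5-yl]methyl}-6-ethyl-4-hydroxy-5-methyl-2H-pyran-2-one, via Mannich base 3-[(dimethylamino)methyl]-6-ethyl-4-hydroxy-5-methyl-2H-pyran-2-one 14 (not isolated), via 6-ethyl-5-methyl-3-methylidene-2H-pyran-2,4(3H)-dione 15 (not isolated)
Conditions: 13, Me2N=CH2+ I− (1.0 equiv), CHCl3, rt; then 9 (1.0 equiv), rt to 40 °C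
Reagents that add atoms: N,N-dimethylmethyleneiminium iodide (Eschenmoser's salt), C=[N+](C)C.[I-]
Why: Mannich reaction at C3' of the pyranone, loss of dimethylamine to the methylidene dione and conjugate addition of C5 of 9, the only free position of ring A, is the established way to make methylene-bridged phloroglucinol–pyranone heterodimers; the neutral, near-ambient conditions should spare both stereocentres and the isopropenyl group.

## Compound list

1 | (2S)-2-methylbutanoic acid | CC[C@H](C)C(=O)O | starting material
2 | benzene-1,3,5-triol (phloroglucinol) | Oc1cc(O)cc(O)c1 | starting material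
3 | (2S)-2-methylbutanoyl chloride | CC[C@H](C)C(=O)Cl | intermediate (not isolated)
4 | (2S)-2-methyl-1-(2,4,6-trihydroxyphenyl)butan-1-one | CC[C@H](C)C(=O)c1c(O)cc(O)cc1O | intermediate
5 | (2S)-1-[2-hydroxy-4,6-bis(methoxymethoxy)phenyl]-2-methylbutan-1-one | CC[C@H](C)C(=O)c1c(O)cc(OCOC)cc1OCOC | intermediate
6 | (2S)-1-[2-hydroxy-3-iodo-4,6-bis(methoxymethoxy)phenyl]-2-methylbutan-1-one | CC[C@H](C)C(=O)c1c(O)c(I)c(OCOC)cc1OCOC | intermediate
7 | 2-methylbuta-1,3-diene (isoprene) | C=CC(C)=C | starting material
8 | (2S)-1-[(2S)-4,6-bis(methoxymethoxy)-2-(prop-1-en-2-yl)-2,3-dihydro-1-benzofuran-7-yl]-2-methylbutan-1-one | C=C(C)[C@@H]1Cc2c(OCOC)cc(OCOC)c(C(=O)[C@@H](C)CC)c2O1 | intermediate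
9 | (2S)-1-[(2S)-4,6-dihydroxy-2-(prop-1-en-2-yl)-2,3-dihydro-1-benzofuran-7-yl]-2-methylbutan-1-one | C=C(C)[C@@H]1Cc2c(O)cc(O)c(C(=O)[C@@H](C)CC)c2O1 | intermediate
10 | methyl 3-oxopentanoate | CCC(=O)CC(=O)OC | starting material
11 | N-methoxy-N-methylpropanamide | CCC(=O)N(C)OC | starting material
12 | methyl 4-methyl-3,5-dioxoheptanoate | CCC(=O)C(C)C(=O)CC(=O)OC | intermediate (not isolated)
13 | 6-ethyl-4-hydroxy-5-methyl-2H-pyran-2-one | CCc1oc(=O)cc(O)c1C | intermediate
14 | 3-[(dimethylamino)methyl]-6-ethyl-4-hydroxy-5-methyl-2H-pyran-2-one | CCc1oc(=O)c(CN(C)C)c(O)c1C | intermediate (not isolated)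
15 | 6-ethyl-5-methyl-3-methylidene-2H-pyran-2,4(3H)-dione | CCC1=C(C)C(=O)C(=C)C(=O)O1 | intermediate (not isolated)
16 | 3-{[(2S)-4,6-dihydroxy-7-[(2S)-2-methylbutanoyl]-2-(prop-1-en-2-yl)-2,3-dihydro-1-benzofuran-5-yl]methyl}-6-ethyl-4-hydroxy-5-methyl-2H-pyran-2-one | C=C(C)[C@@H]1Cc2c(O)c(Cc3c(O)c(C)c(CC)oc3=O)c(O)c(C(=O)[C@@H](C)CC)c2O1 | target

## Step count and risk

Total: 7 steps. Longest linear sequence: 6 steps (steps 1, 2, 3, 4, 5 and 7); step 6 is a one-step side branch.

**Step 4 (key step).**
- What may go wrong: beta-hydride elimination of the allylpalladium intermediate to an aryl diene, slow insertion or protodeiodination, or weak enantio-induction. The arylpalladium is flanked by two ortho substituents and the chelated phenoxide is a weak nucleophile. Reversible re-ionisation of the allylic aryl ether could also erode selectivity.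
- Fallback, from 6 back to 8, by known reactions:
  - Stille coupling of 6 with tributyl(3-methylbut-2-en-1-yl)stannane and Pd(PPh3)4 should give the prenyl phenol (2S)-1-[2-hydroxy-4,6-bis(methoxymethoxy)-3-(3-methylbut-2-en-1-yl)phenyl]-2-methylbutan-1-one F1.
  - Shi epoxidation (fructose-derived chiral ketone, KHSO5, buffered with K2CO3), with the ketone enantiomer chosen for the (R)-epoxide, should give (2S)-1-[3-{[(2R)-3,3-dimethyloxiran-2-yl]methyl}-2-hydroxy-4,6-bis(methoxymethoxy)phenyl]-2-methylbutan-1-one F2.
  - Under the basic conditions the only free phenoxide should open F2 5-exo at the secondary carbon with inversion, giving the tertiary alcohol (2S)-1-[(2S)-2-(2-hydroxypropan-2-yl)-4,6-bis(methoxymethoxy)-2,3-dihydro-1-benzofuran-7-yl]-2-methylbutan-1-one F3.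
  - Syn dehydration of F3 with the Burgess reagent towards a methyl group should return the route to 8.

**Step 5.**
- What may go wrong: ionisation of the allylic C2–O1 bond or addition across the isopropenyl group while the acetals are cleaved, because any acetal cleavage needs an electrophilic activator.
- Fallback, from 4 back to 9, with a fluoride-labile protecting group in place of the acetal:
  - Bis-silylation of 4 (TBSCl, imidazole) should give (2S)-1-[2,4-bis(tert-butyldimethylsilyloxy)-6-hydroxyphenyl]-2-methylbutan-1-one F4.
  - Iodination as in step 3 should give (2S)-1-[4,6-bis(tert-butyldimethylsilyloxy)-2-hydroxy-3-iodophenyl]-2-methylbutan-1-one F5.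
  - Annulation with 7 as in step 4 should give (2S)-1-[(2S)-4,6-bis(tert-butyldimethylsilyloxy)-2-(prop-1-en-2-yl)-2,3-dihydro-1-benzofuran-7-yl]-2-methylbutan-1-one F6.
  - n-Bu4NF buffered with AcOH in THF at 0 °C should then give 9 without any acid.

**Step 1.**
- What may go wrong: partial racemisation of C2'', through ketene formation from the acyl chloride or enolisation of the aluminium-bound ketone; over-acylation is a lesser concern. The enantiomeric purity of 4 should be checked on a chiral phase before going on.
- Fallback, from 1 and 2 to 5, avoiding Lewis acid altogether: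
  - 1 is converted with N,O-dimethylhydroxylamine and a carbodiimide into the Weinreb amide (2S)-N-methoxy-N,2-dimethylbutanamide F7.
  - 2 is converted with MOMCl and NaH into 1,3,5-tris(methoxymethoxy)benzene F8.
  - Ortho-lithiation of F8 (n-BuLi, THF, 0 °C) and addition to F7 at −78 °C should give (2S)-2-methyl-1-[2,4,6-tris(methoxymethoxy)phenyl]butan-1-one F9.
  - Chelation-assisted cleavage of one acetal next to the ketone (one equivalent of HCl in MeOH, 0 °C) should give 5.

**Step 7.**
- What may go wrong: self-condensation of the pyranone through 15 to the methylene-bridged homodimer, or reversible Mannich exchange that leaves 9 unreacted. The pyranone is a better nucleophile towards 15 than the hindered C5 of 9.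
- Fallback, from 9 and 13 to 16, with the roles of the partners reversed:
  - 9 is aminomethylated first at C5 with the iminium salt to the benzylic amine (2S)-1-[(2S)-5-[(dimethylamino)methyl]-4,6-dihydroxy-2-(prop-1-en-2-yl)-2,3-dihydro-1-benzofuran-7-yl]-2-methylbutan-1-one F10.
  - Warming F10 with 13 in dioxane should expel dimethylamine to give the o-quinone methide of ring A, which C3' of the pyranone then captures.

**Step 3.**
- What may go wrong: iodination at the ring carbon between the two MOM ethers (para to the phenol) or di-iodination, because both free positions are strongly activated.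
- Fallback, from 4 to 6, letting symmetry rather than a directing effect fix the position:
  - 4 is iodinated first with one equivalent of BnMe3N·ICl2; its two free ring positions are equivalent, so only (2S)-2-methyl-1-(2,4,6-trihydroxy-3-iodophenyl)butan-1-one F11 can form.
  - MOMCl and i-Pr2NEt should then cap the para hydroxyl and the unhindered ortho hydroxyl, leaving free the hydroxyl that is both chelated and flanked by iodine, which is 6.

## Further compounds

F1 | step 4 | (2S)-1-[2-hydroxy-4,6-bis(methoxymethoxy)-3-(3-methylbut-2-en-1-yl)phenyl]-2-methylbutan-1-one | CC[C@H](C)C(=O)c1c(O)c(CC=C(C)C)c(OCOC)cc1OCOC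
F2 | step 4 | (2S)-1-[3-{[(2R)-3,3-dimethyloxiran-2-yl]methyl}-2-hydroxy-4,6-bis(methoxymethoxy)phenyl]-2-methylbutan-1-one | CC[C@H](C)C(=O)c1c(O)c(C[C@H]2OC2(C)C)c(OCOC)cc1OCOC
F3 | step 4 | (2S)-1-[(2S)-2-(2-hydroxypropan-2-yl)-4,6-bis(methoxymethoxy)-2,3-dihydro-1-benzofuran-7-yl]-2-methylbutan-1-one | CC(C)(O)[C@@H]1Cc2c(OCOC)cc(OCOC)c(C(=O)[C@@H](C)CC)c2O1
F4 | step 5 | (2S)-1-[2,4-bis(tert-butyldimethylsilyloxy)-6-hydroxyphenyl]-2-methylbutan-1-one | CC[C@H](C)C(=O)c1c(O)cc(O[Si](C)(C)C(C)(C)C)cc1O[Si](C)(C)C(C)(C)C
F5 | step 5 | (2S)-1-[4,6-bis(tert-butyldimethylsilyloxy)-2-hydroxy-3-iodophenyl]-2-methylbutan-1-one | CC[C@H](C)C(=O)c1c(O)c(I)c(O[Si](C)(C)C(C)(C)C)cc1O[Si](C)(C)C(C)(C)C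
F6 | step 5 | (2S)-1-[(2S)-4,6-bis(tert-butyldimethylsilyloxy)-2-(prop-1-en-2-yl)-2,3-dihydro-1-benzofuran-7-yl]-2-methylbutan-1-one | C=C(C)[C@@H]1Cc2c(O[Si](C)(C)C(C)(C)C)cc(O[Si](C)(C)C(C)(C)C)c(C(=O)[C@@H](C)CC)c2O1
F7 | step 1 | (2S)-N-methoxy-N,2-dimethylbutanamide | CC[C@H](C)C(=O)N(C)OC
F8 | step 1 | 1,3,5-tris(methoxymethoxy)benzene | COCOc1cc(OCOC)cc(OCOC)c1
F9 | step 1 | (2S)-2-methyl-1-[2,4,6-tris(methoxymethoxy)phenyl]butan-1-one | CC[C@H](C)C(=O)c1c(OCOC)cc(OCOC)cc1OCOC
F10 | step 7 | (2S)-1-[(2S)-5-[(dimethylamino)methyl]-4,6-dihydroxy-2-(prop-1-en-2-yl)-2,3-dihydro-1-benzofuran-7-yl]-2-methylbutan-1-one | C=C(C)[C@@H]1Cc2c(O)c(CN(C)C)c(O)c(C(=O)[C@@H](C)CC)c2O1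
F11 | step 3 | (2S)-2-methyl-1-(2,4,6-trihydroxy-3-iodophenyl)butan-1-one | CC[C@H](C)C(=O)c1c(O)cc(O)c(I)c1O
A1 | alternative 1 | (2S)-2-methyl-1-[2,4,6-trihydroxy-3-(3-methylbut-2-en-1-yl)phenyl]butan-1-one | CC[C@H](C)C(=O)c1c(O)c(CC=C(C)C)c(O)cc1O
A2 | alternative 1 | (2S)-1-[(2S)-4,6-dihydroxy-2-(2-hydroxypropan-2-yl)-2,3-dihydro-1-benzofuran-7-yl]-2-methylbutan-1-one | CC(C)(O)[C@@H]1Cc2c(O)cc(O)c(C(=O)[C@@H](C)CC)c2O1
A3 | alternative 1 | (2S)-1-[(2S)-4,6-dihydroxy-2-(2-hydroxypropan-2-yl)-2,3-dihydro-1-benzofuran-5-yl]-2-methylbutan-1-one | CC(C)(O)[C@@H]1Cc2c(O)c(C(=O)[C@@H](C)CC)c(O)cc2O1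
A4 | alternative 2 | (2E)-4-{2-hydroxy-4,6-bis(methoxymethoxy)-3-[(2S)-2-methylbutanoyl]phenyl}-2-methylbut-2-en-1-yl methyl carbonate | CC[C@H](C)C(=O)c1c(O)c(C/C=C(\C)COC(=O)OC)c(OCOC)cc1OCOC
A5 | alternative 3 | 2-iodobenzene-1,3,5-triol | Oc1cc(O)c(I)c(O)c1
A6 | alternative 3 | (2S)-2-(prop-1-en-2-yl)-2,3-dihydro-1-benzofuran-4,6-diol | C=C(C)[C@@H]1Cc2c(O)cc(O)cc2O1
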